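**Retrosynthetic overview**

- Diplotrin A is taken back to its 2',5'-bis-pivalate, so the air-sensitive methoxyhydroquinone ring B is unmasked only in the last step.
- Ring C is the only ring made. It is closed by forming C4–C4a through intramolecular Friedel–Crafts acylation of an (E)-3-aryloxy-2-methoxy-3-arylacrylic acid.
- The strategy rests on C4a of ring A. It is the only unsubstituted carbon ortho to the ether oxygen O1, because the other ortho carbon, C8, carries a methoxy group, and it lies para to the C7 methoxy group. An acylium at C4 can therefore close only there.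
- The acid comes from its tert-butyl ester. The O1–C2 bond is made by addition–elimination of 2,3-dimethoxyphenoxide on a β-triflyloxy acrylate, and the C2–C3 bond by crossed Claisen acylation of tert-butyl methoxyacetate with the ring B aroyl chloride.
- The ring B acid comes from 2-hydroxy-4-methoxybenzoic acid by para-hydroxylation (Elbs) and pivaloylation. Rings A and B are bought.

Key step: step 7

Remark: the C2=C3 double bond (flavone numbering) of 10, 12, 13 and 14 is drawn E, as expected from a chelated enolate and substitution with retention. The ring closure is expected to accept either geometric isomer.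

**Step 1**
Reactants: 1 2-hydroxy-4-methoxybenzoic acid
Product: 3 2,5-dihydroxy-4-methoxybenzoic acid, via aryl hydrogen sulfate 2 (not isolated)
Conditions: K2S2O8, aq. NaOH, 5 °C → rt; then aq. HCl, 70 °C
Reagents that add atoms: potassium peroxodisulfate K2S2O8, [K+].[K+].[O-]S(=O)(=O)OOS(=O)(=O)[O-]
Why: Elbs persulfate oxidation, in which the phenoxide attacks the peroxide oxygen through C5, the only free carbon para to the C2 hydroxyl, and the resulting aryl sulfate is hydrolysed by acid to the hydroquinone; a modest conversion is expected and is acceptable at the first step from a cheap acid.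

**Step 2**
Reactants: 3 2,5-dihydroxy-4-methoxybenzoic acid; 4 pivaloyl chloride
Product: 6 4-methoxy-2,5-bis(pivaloyloxy)benzoic acid, via mixed pivalic anhydride 5 (not isolated)
Conditions: PivCl (3.5 equiv), pyridine, DMAP (cat.), CH2Cl2, 0 °C → rt; then H2O, THF, rt
Reagents that add atoms: pivaloyl chloride, CC(C)(C)C(=O)Cl
Why: DMAP-catalysed O-acylation (nucleophilic acyl substitution) with an excess of 4 should esterify both phenols and convert the carboxyl group into a mixed anhydride, so three equivalents of the acid chloride are consumed; water then cleaves the anhydride back to the free acid while the hindered aryl pivalates are left intact, so two pivaloyl groups remain in 6.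

**Step 3**
Reactants: 6 4-methoxy-2,5-bis(pivaloyloxy)benzoic acid; 7 tert-butyl methoxyacetate
Product: 9 tert-butyl 2-methoxy-3-[4-methoxy-2,5-bis(pivaloyloxy)phenyl]-3-oxopropanoate (racemic at C2), via aroyl chloride 8 (not isolated)
Conditions: (COCl)2, DMF (cat.), CH2Cl2, 0 °C → rt, evaporate; then 7 (2.2 equiv), LiN(SiMe3)2 (2.1 equiv), THF, −78 °C, addition of 8 to the enolate; AcOH, −78 °C
Reagents that add atoms: none
Why: crossed Claisen condensation, in which the lithium enolate of 7 is C-acylated by the aroyl chloride, the tert-butyl ester suppresses self-condensation, the second equivalent of enolate deprotonates the product and so prevents double acylation, and −78 °C with a cold acidic quench keeps the enolates away from the hindered aryl pivalates; the new C2 centre is racemic and is removed again on enolisation in step 4.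

**Step 4**
Reactants: 9 tert-butyl 2-methoxy-3-[4-methoxy-2,5-bis(pivaloyloxy)phenyl]-3-oxopropanoate
Product: 10 tert-butyl (E)-2-methoxy-3-[4-methoxy-2,5-bis(pivaloyloxy)phenyl]-3-(trifluoromethylsulfonyloxy)prop-2-enoate
Conditions: NaH (1.1 equiv), Et2O, 0 °C; then Tf2O (1.1 equiv), −78 → 0 °C
Reagents that add atoms: trifluoromethanesulfonic anhydride, O=S(=O)(OS(=O)(=O)C(F)(F)F)C(F)(F)F
Why: enolate O-sulfonylation, in which the sodium enolate is chelated between the ketone oxygen and the ester carbonyl so that the triflate should end cis to the ester (E descriptor, because the methoxy group outranks the ester carbon), and the short exposure at or below 0 °C limits migration of the ortho pivaloyl group to the enolate oxygen.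

**Step 5**
Reactants: 10 tert-butyl (E)-2-methoxy-3-[4-methoxy-2,5-bis(pivaloyloxy)phenyl]-3-(trifluoromethylsulfonyloxy)prop-2-enoate; 11 2,3-dimethoxyphenol
Product: 12 tert-butyl (E)-3-(2,3-dimethoxyphenoxy)-2-methoxy-3-[4-methoxy-2,5-bis(pivaloyloxy)phenyl]prop-2-enoate
Conditions: 11 (1.05 equiv), Cs2CO3 (1.1 equiv), MeCN, 0 °C → rt
Reagents that add atoms: none
Why: nucleophilic vinylic substitution by addition–elimination, in which the phenoxide adds to the triflate-bearing β-carbon of the acrylate and the ester enolate expels triflate before it rotates, so the aryloxy group should end cis to the ester (E), while one equivalent of phenoxide at or below room temperature should spare the hindered pivalates; any Z isomer can be carried forward.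

**Step 6**
Reactants: 12 tert-butyl (E)-3-(2,3-dimethoxyphenoxy)-2-methoxy-3-[4-methoxy-2,5-bis(pivaloyloxy)phenyl]prop-2-enoate
Product: 13 (E)-3-(2,3-dimethoxyphenoxy)-2-methoxy-3-[4-methoxy-2,5-bis(pivaloyloxy)phenyl]prop-2-enoic acid
Conditions: CF3CO2H–CH2Cl2 (1:4), 0 °C → rt
Reagents that add atoms: none
Why: acid-mediated tert-butyl ester cleavage through the tert-butyl cation, which leaves as isobutene; aryl pivalates, methyl ethers and the ester-deactivated enol ether tolerate CF3CO2H, and dilution and low temperature limit tert-butylation of ring A.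

**Step 7**
Reactants: 13 (E)-3-(2,3-dimethoxyphenoxy)-2-methoxy-3-[4-methoxy-2,5-bis(pivaloyloxy)phenyl]prop-2-enoic acid
Product: 15 2-[4-methoxy-2,5-bis(pivaloyloxy)phenyl]-3,7,8-trimethoxy-4H-chromen-4-one, via mixed trifluoroacetic anhydride 14 (not isolated)
Conditions: (CF3CO)2O (3 equiv), CF3SO3H (0.1 equiv), CH2Cl2, 0 °C → rt
Reagents that add atoms: none
Why: (CF3CO)2O converts the acid into mixed anhydride 14, which CF3SO3H ionises to a β-aryloxy acylium ion; this attacks ring A at C4a, the carbon ortho to the ether oxygen and para to the C7 methoxy group, and loss of a proton gives the chromen-4-one. The closest known reaction is the acid-mediated intramolecular Friedel–Crafts acylation of 3-aryloxyacrylic and 3-aryloxycinnamic acids to chromones and flavones. Ring C closes in a 6-exo mode, the acyl carbon becoming C4 with its oxygen outside the ring, and no stereocentre is formed. The site on ring A is fixed because the other carbon ortho to the ether oxygen carries the C8 methoxy group. Attack on ring B, which would give a five-membered indenone, is disfavoured by the two electron-withdrawing pivalates and by the trans relation of ring B and the carboxyl group in the E isomer. Any Z isomer should equilibrate through the ketene–oxocarbenium resonance form of the acylium, which lowers the C2–C3 bond order, and drain into the chromone.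

**Step 8**
Reactants: 15 2-[4-methoxy-2,5-bis(pivaloyloxy)phenyl]-3,7,8-trimethoxy-4H-chromen-4-one
Product: 16 diplotrin A, 2-(2,5-dihydroxy-4-methoxyphenyl)-3,7,8-trimethoxy-4H-chromen-4-one
Conditions: K2CO3 (3 equiv), degassed MeOH, argon, rt; then aq. NH4Cl under argon
Reagents that add atoms: none
Why: base-mediated transesterification (methanolysis) of the two aryl pivalates, which are far more reactive than the four methyl ethers or the chromone, while exclusion of oxygen should keep the methoxyhydroquinone ring B from oxidising to the quinone.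

**Compound list**

1 | 2-hydroxy-4-methoxybenzoic acid | COc1ccc(C(=O)O)c(O)c1 | starting material
2 | 2-hydroxy-4-methoxy-5-(sulfooxy)benzoic acid (aryl hydrogen sulfate, present as its salt in the alkaline solution) | COc1cc(O)c(C(=O)O)cc1OS(=O)(=O)O | intermediate
3 | 2,5-dihydroxy-4-methoxybenzoic acid | COc1cc(O)c(C(=O)O)cc1O | intermediate
4 | pivaloyl chloride | CC(C)(C)C(=O)Cl | starting material
5 | 4-methoxy-2,5-bis(pivaloyloxy)benzoic pivalic anhydride | COc1cc(OC(=O)C(C)(C)C)c(C(=O)OC(=O)C(C)(C)C)cc1OC(=O)C(C)(C)C | intermediate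
6 | 4-methoxy-2,5-bis(pivaloyloxy)benzoic acid | COc1cc(OC(=O)C(C)(C)C)c(C(=O)O)cc1OC(=O)C(C)(C)C | intermediate
7 | tert-butyl methoxyacetate | COCC(=O)OC(C)(C)C | starting material
8 | 4-methoxy-2,5-bis(pivaloyloxy)benzoyl chloride | COc1cc(OC(=O)C(C)(C)C)c(C(Cl)=O)cc1OC(=O)C(C)(C)C | intermediate
9 | tert-butyl 2-methoxy-3-[4-methoxy-2,5-bis(pivaloyloxy)phenyl]-3-oxopropanoate (racemic) | COC(C(=O)OC(C)(C)C)C(=O)c1cc(OC(=O)C(C)(C)C)c(OC)cc1OC(=O)C(C)(C)C | intermediate
10 | tert-butyl (E)-2-methoxy-3-[4-methoxy-2,5-bis(pivaloyloxy)phenyl]-3-(trifluoromethylsulfonyloxy)prop-2-enoate (triflate cis to the ester) | FC(F)(F)S(=O)(=O)O/C(c1cc(OC(=O)C(C)(C)C)c(OC)cc1OC(=O)C(C)(C)C)=C(/OC)C(=O)OC(C)(C)C | intermediate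
11 | 2,3-dimethoxyphenol | COc1cccc(O)c1OC | starting material
12 | tert-butyl (E)-3-(2,3-dimethoxyphenoxy)-2-methoxy-3-[4-methoxy-2,5-bis(pivaloyloxy)phenyl]prop-2-enoate (aryloxy cis to the ester) | COc1cccc(O/C(c2cc(OC(=O)C(C)(C)C)c(OC)cc2OC(=O)C(C)(C)C)=C(/OC)C(=O)OC(C)(C)C)c1OC | intermediate
13 | (E)-3-(2,3-dimethoxyphenoxy)-2-methoxy-3-[4-methoxy-2,5-bis(pivaloyloxy)phenyl]prop-2-enoic acid | COc1cccc(O/C(c2cc(OC(=O)C(C)(C)C)c(OC)cc2OC(=O)C(C)(C)C)=C(/OC)C(=O)O)c1OC | intermediate
14 | (E)-3-(2,3-dimethoxyphenoxy)-2-methoxy-3-[4-methoxy-2,5-bis(pivaloyloxy)phenyl]prop-2-enoic trifluoroacetic anhydride | COc1cccc(O/C(c2cc(OC(=O)C(C)(C)C)c(OC)cc2OC(=O)C(C)(C)C)=C(/OC)C(=O)OC(=O)C(F)(F)F)c1OC | intermediate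
15 | 2-[4-methoxy-2,5-bis(pivaloyloxy)phenyl]-3,7,8-trimethoxy-4H-chromen-4-one | COc1cc(OC(=O)C(C)(C)C)c(-c2oc3c(OC)c(OC)ccc3c(=O)c2OC)cc1OC(=O)C(C)(C)C | intermediate
16 | diplotrin A, 2-(2,5-dihydroxy-4-methoxyphenyl)-3,7,8-trimethoxy-4H-chromen-4-one | COc1cc(O)c(-c2oc3c(OC)c(OC)ccc3c(=O)c2OC)cc1O | target

Total step count: 8. Longest linear sequence: 8 steps (1 to 16).

**Steps most likely to fail, with fallbacks**

Step 5. Three things may go wrong. The phenoxide may attack the sulfur of the triflate, which cleaves S–O and returns the enolate of 9. It may attack the aryl pivalates, which transfers an acyl group. Addition at the hindered β-carbon, which the α-methoxy group makes less electrophilic, may also be too slow. The fallback sets out from 10 and 11 and comes back at 12 in one operation, making no new compound (F0). It is a palladium-catalysed C–O cross-coupling with Pd2(dba)3, 2-di-tert-butylphosphino-2',4',6'-triisopropylbiphenyl and K3PO4 in toluene at 80 °C. Zerovalent palladium inserts into the C–OTf bond, phenoxide replaces triflate on the metal, and C–O reductive elimination gives the aryl enol ether. The nucleophile is delivered to palladium, not to carbon or sulfur, and the weak, poorly soluble base keeps the concentration of free phenoxide low.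

Step 7. The donor-stabilised acylium may be too weak an electrophile, so that ring closure is overtaken by intermolecular trifluoroacetylation of ring A, acid cleavage of the aryl enol ether or acyl scrambling of the pivalates. The fallback builds ring C in the classical order, with the C4–C4a bond made first. It sets out from 11 and 8 and comes back at 15.
- 2,3-Dimethoxyphenol 11 is acylated ortho to its hydroxyl with methoxyacetic acid and BF3·OEt2 at 80 °C (ester formation and Fries shift in the flask). This should give 1-(2-hydroxy-3,4-dimethoxyphenyl)-2-methoxyethan-1-one F1.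
- The phenol of F1 is esterified with aroyl chloride 8 (pyridine, DMAP, CH2Cl2) to 6-(methoxyacetyl)-2,3-dimethoxyphenyl 4-methoxy-2,5-bis(pivaloyloxy)benzoate F2.
- A Baker–Venkataraman acyl shift with LiN(SiMe3)2 in THF at −78 → 0 °C should give 1-(2-hydroxy-3,4-dimethoxyphenyl)-2-methoxy-3-[4-methoxy-2,5-bis(pivaloyloxy)phenyl]propane-1,3-dione F3.
- Cyclodehydration of F3 with catalytic H2SO4 in AcOH at 60 °C closes O1–C2 and gives 15.

Step 3. The ortho pivaloyl group may transfer to the oxygen of the new β-keto ester enolate, followed by lactonisation onto the ester to a coumarin, or the ester enolate may attack the aryl pivalates. The fallback avoids any strongly basic enolate. It sets out from 6 and comes back at 9.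
- Acid 6 is converted with 1,1'-carbonyldiimidazole in THF into 1-[4-methoxy-2,5-bis(pivaloyloxy)benzoyl]imidazole F4.
- F4 acylates the magnesium enolate made from potassium mono-tert-butyl malonate, MgCl2 and Et3N in MeCN at rt. Decarboxylation on acidic work-up should give tert-butyl 3-[4-methoxy-2,5-bis(pivaloyloxy)phenyl]-3-oxopropanoate F5.
- Diazo transfer with 4-acetamidobenzenesulfonyl azide and Et3N in MeCN gives tert-butyl 2-diazo-3-[4-methoxy-2,5-bis(pivaloyloxy)phenyl]-3-oxopropanoate F6.
- Rh2(OAc)4-catalysed O–H insertion of the carbenoid from F6 into methanol (CH2Cl2, rt) installs the C2 methoxy group and gives 9.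

**Further compounds**

F0 | step 5 | none | none
F1 | step 7 | 1-(2-hydroxy-3,4-dimethoxyphenyl)-2-methoxyethan-1-one | COCC(=O)c1ccc(OC)c(OC)c1O
F2 | step 7 | 6-(methoxyacetyl)-2,3-dimethoxyphenyl 4-methoxy-2,5-bis(pivaloyloxy)benzoate | COCC(=O)c1ccc(OC)c(OC)c1OC(=O)c2cc(OC(=O)C(C)(C)C)c(OC)cc2OC(=O)C(C)(C)C
F3 | step 7 | 1-(2-hydroxy-3,4-dimethoxyphenyl)-2-methoxy-3-[4-methoxy-2,5-bis(pivaloyloxy)phenyl]propane-1,3-dione (racemic) | COC(C(=O)c1ccc(OC)c(OC)c1O)C(=O)c2cc(OC(=O)C(C)(C)C)c(OC)cc2OC(=O)C(C)(C)C
F4 | step 3 | 1-[4-methoxy-2,5-bis(pivaloyloxy)benzoyl]imidazole | COc1cc(OC(=O)C(C)(C)C)c(C(=O)n2ccnc2)cc1OC(=O)C(C)(C)C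
F5 | step 3 | tert-butyl 3-[4-methoxy-2,5-bis(pivaloyloxy)phenyl]-3-oxopropanoate | CC(C)(C)OC(=O)CC(=O)c1cc(OC(=O)C(C)(C)C)c(OC)cc1OC(=O)C(C)(C)C
F6 | step 3 | tert-butyl 2-diazo-3-[4-methoxy-2,5-bis(pivaloyloxy)phenyl]-3-oxopropanoate | CC(C)(C)OC(=O)C(=[N+]=[N-])C(=O)c1cc(OC(=O)C(C)(C)C)c(OC)cc1OC(=O)C(C)(C)C
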